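**Retrosynthetic overview**

- The strategy rests on ring A: C8a (bearing O1) and C4a (bearing the C4 carbonyl) are neighbours, flanked by C8 (side chain) and C5 (oxygen). They are treated as the two carbons of an aryne, so O1–C8a and C4–C4a are disconnected together and ring C is closed last onto a β-silyloxy ester that already carries C2 (S) and ring B.
- The aryne precursor is an o-silylaryl triflate made from phloroglucinol by two carbamate-directed ortho-metalations (silicon at C4a, iodine at C8) and a Negishi coupling that forms the C8–C1'' bond.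
- The side chain comes from (R)-(+)-limonene: ring cleavage keeps its stereocentre as C2'', followed by methylenation and a one-carbon degradation to a primary iodide.
- The C2 carbinol comes from asymmetric transfer hydrogenation of a β-keto ester built on 4'-hydroxyacetophenone; it is silylated so that fluoride releases the alkoxide in a medium free of O–H.
- Ring order: A and B are bought, ring C is formed in the annulation, and the three methoxymethyl ethers are removed at the end.

Key step: step 16

Remark: flavanone numbering is used for ring atoms (C1'' benzylic, C2'' the side-chain stereocentre), and commercial (R)-(+)-limonene is taken to be of high enantiomeric purity.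

**Route**

Step 1
Reactants: 1 phloroglucinol; 2 chloromethyl methyl ether
Product: 3 3,5-bis(methoxymethoxy)phenol
Conditions: MOMCl (2.0 equiv), i-Pr2NEt (2.2 equiv), DMF, 0 °C → rt; chromatography
Reagents that add atoms: chloromethyl methyl ether, COCCl
Why: Williamson-type O-alkylation with the α-chloro ether is statistical, so two equivalents are used and the bis-ether is separated from the mono-ether (re-submitted) and the tris-ether.

Step 2
Reactants: 3 3,5-bis(methoxymethoxy)phenol; 4 N,N-diethylcarbamoyl chloride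
Product: 5 3,5-bis(methoxymethoxy)phenyl N,N-diethylcarbamate
Conditions: ClCONEt2, K2CO3, MeCN, reflux
Reagents that add atoms: N,N-diethylcarbamoyl chloride, CCN(CC)C(Cl)=O
Why: O-carbamoylation of the phenoxide (acyl substitution) installs the strongest oxygen-based directing group for the two metalations that follow.

Step 3
Reactants: 5 3,5-bis(methoxymethoxy)phenyl N,N-diethylcarbamate; 6 chlorotrimethylsilane
Product: 8 3,5-bis(methoxymethoxy)-2-(trimethylsilyl)phenyl N,N-diethylcarbamate, via aryllithium 7 (not isolated)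
Conditions: s-BuLi, TMEDA, THF, −78 °C; TMSCl, −78 °C → rt
Reagents that add atoms: chlorotrimethylsilane, C[Si](C)(C)Cl
Why: Directed ortho-metalation takes place at the position flanked by the carbamate and a methoxymethoxy group, and silylation at −78 °C is faster than anionic Fries rearrangement.

Step 4
Reactants: 8 3,5-bis(methoxymethoxy)-2-(trimethylsilyl)phenyl N,N-diethylcarbamate; 9 iodine
Product: 11 2-iodo-3,5-bis(methoxymethoxy)-6-(trimethylsilyl)phenyl N,N-diethylcarbamate, via aryllithium 10 (not isolated)
Conditions: s-BuLi, TMEDA, THF, −78 °C; I2 (THF), −78 °C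
Reagents that add atoms: iodine, II
Why: A second directed ortho-metalation should go to the remaining carbamate-flanked position, not to the CH between the two methoxymethoxy groups, because the carbamate is the stronger director, and iodinolysis gives the aryl iodide.

Step 5
Reactants: 12 (R)-(+)-limonene; 13 ozone
Product: 15 (3R)-6-oxo-3-(prop-1-en-2-yl)heptanal, via limonene 1,2-ozonide 14 (not isolated)
Conditions: O3 (1.0 equiv), CH2Cl2, −78 °C; Me2S, −78 °C → rt
Reagents that add atoms: ozone, [O-][O+]=O
Why: Ozonolysis with reductive work-up cleaves the electron-richer trisubstituted ring alkene in preference to the isopropenyl group and leaves the stereocentre untouched.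

Step 6
Reactants: 15 (3R)-6-oxo-3-(prop-1-en-2-yl)heptanal; 16 sodium chlorite
Product: 17 (3R)-6-oxo-3-(prop-1-en-2-yl)heptanoic acid
Conditions: NaClO2, NaH2PO4, 2-methylbut-2-ene, t-BuOH/H2O, 0 °C → rt
Reagents that add atoms: sodium chlorite, [Na+].[O-]Cl=O
Why: Pinnick oxidation converts only the aldehyde, the alkene scavenger removing hypochlorous acid before it can attack the isopropenyl group.

Step 7
Reactants: 17 (3R)-6-oxo-3-(prop-1-en-2-yl)heptanoic acid; 18 methyltriphenylphosphonium bromide
Product: 19 (3R)-6-methyl-3-(prop-1-en-2-yl)hept-6-enoic acid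
Conditions: Ph3PCH3Br (3.5 equiv), KOt-Bu (3.4 equiv), THF, 0 °C → rt; aq. citric acid
Reagents that add atoms: methyltriphenylphosphonium bromide, C[P+](c1ccccc1)(c1ccccc1)c1ccccc1.[Br-]
Why: Wittig methylenation of the methyl ketone proceeds on the inert carboxylate salt, and the stereocentre, β to the carboxylate and γ to the ketone, cannot epimerise.

Step 8
Reactants: 19 (3R)-6-methyl-3-(prop-1-en-2-yl)hept-6-enoic acid; 20 1-hydroxypyridine-2(1H)-thione; 21 iodoform
Product: 23 (3S)-3-(iodomethyl)-2,6-dimethylhepta-1,6-diene, via thiohydroxamate ester 22 (not isolated)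
Conditions: 20, DCC, DMAP (cat.), CH2Cl2, 0 °C, dark; CHI3 (3 equiv), PhH, visible light, rt
Reagents that add atoms: iodoform, IC(I)I
Why: In this Barton decarboxylative iodination the primary radical left after loss of CO2 should take iodine from the excess iodoform faster than it can cyclise onto the remote alkene or undergo a vinyl shift, and the stereocentre β to the radical is not involved.

Step 9
Reactants: 23 (3S)-3-(iodomethyl)-2,6-dimethylhepta-1,6-diene; 11 2-iodo-3,5-bis(methoxymethoxy)-6-(trimethylsilyl)phenyl N,N-diethylcarbamate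
Product: 26 2-[(2R)-5-methyl-2-(prop-1-en-2-yl)hex-5-en-1-yl]-3,5-bis(methoxymethoxy)-6-(trimethylsilyl)phenyl N,N-diethylcarbamate, via alkyllithium 24 (not isolated), via alkylzinc chloride 25 (not isolated)
Conditions: 23, t-BuLi (2.1 equiv), Et2O/pentane, −78 °C; ZnCl2 (THF), −78 °C → rt; 11, Pd2(dba)3 (cat.), SPhos (cat.), THF, 50 °C
Reagents that add atoms: none
Why: Iodine–lithium exchange at −78 °C (too cold for carbolithiation of the alkene), transmetalation to zinc and Negishi coupling with the di-ortho-substituted aryl iodide on zerovalent palladium bearing a bulky biarylphosphine should join C8 to C1'', reductive elimination outpacing β-hydride elimination.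

Step 10
Reactants: 26 2-[(2R)-5-methyl-2-(prop-1-en-2-yl)hex-5-en-1-yl]-3,5-bis(methoxymethoxy)-6-(trimethylsilyl)phenyl N,N-diethylcarbamate
Product: 27 2-[(2R)-5-methyl-2-(prop-1-en-2-yl)hex-5-en-1-yl]-3,5-bis(methoxymethoxy)-6-(trimethylsilyl)phenol
Conditions: LiAlH4, THF, 0 → 65 °C; aq. potassium sodium tartrate
Reagents that add atoms: none
Why: Hydride attack at the carbamate carbonyl (reductive cleavage of an aryl carbamate) frees the phenol while alkenes, acetals and the aryl–silicon bond are inert to LiAlH4.

Step 11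
Reactants: 27 2-[(2R)-5-methyl-2-(prop-1-en-2-yl)hex-5-en-1-yl]-3,5-bis(methoxymethoxy)-6-(trimethylsilyl)phenol; 28 trifluoromethanesulfonic anhydride
Product: 29 2-[(2R)-5-methyl-2-(prop-1-en-2-yl)hex-5-en-1-yl]-3,5-bis(methoxymethoxy)-6-(trimethylsilyl)phenyl trifluoromethanesulfonate
Conditions: Tf2O, pyridine, CH2Cl2, −78 → 0 °C
Reagents that add atoms: trifluoromethanesulfonic anhydride, O=S(=O)(OS(=O)(=O)C(F)(F)F)C(F)(F)F
Why: O-sulfonylation of the hindered phenol under pyridine buffering gives the o-silylaryl triflate without harming the acetals or alkenes.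

Step 12
Reactants: 30 4'-hydroxyacetophenone; 2 chloromethyl methyl ether
Product: 31 4'-(methoxymethoxy)acetophenone
Conditions: MOMCl, i-Pr2NEt, CH2Cl2, 0 °C → rt
Reagents that add atoms: chloromethyl methyl ether, COCCl
Why: Williamson-type O-alkylation protects the phenol as the same acetal used on ring A.

Step 13
Reactants: 31 4'-(methoxymethoxy)acetophenone; 32 dimethyl carbonate
Product: 33 methyl 3-[4-(methoxymethoxy)phenyl]-3-oxopropanoate
Conditions: NaH (2.5 equiv), (MeO)2CO, THF, reflux; AcOH quench
Reagents that add atoms: dimethyl carbonate, COC(=O)OC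
Why: Crossed Claisen condensation of the ketone enolate with the carbonate is driven by deprotonation of the β-keto ester formed.

Step 14
Reactants: 33 methyl 3-[4-(methoxymethoxy)phenyl]-3-oxopropanoate
Product: 34 methyl (3S)-3-hydroxy-3-[4-(methoxymethoxy)phenyl]propanoate
Conditions: RuCl[(S,S)-TsDPEN](p-cymene) (cat.), HCO2H/Et3N (5:2), 40 °C
Reagents that add atoms: none
Why: In this Noyori–Ikariya asymmetric transfer hydrogenation the (S,S)-ligand places the aryl group against the η6-arene of the catalyst, so hydride should reach the same ketone face as with acetophenone and give the S carbinol, the ester and acetal being inert.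

Step 15
Reactants: 34 methyl (3S)-3-hydroxy-3-[4-(methoxymethoxy)phenyl]propanoate; 6 chlorotrimethylsilane
Product: 35 methyl (3S)-3-[4-(methoxymethoxy)phenyl]-3-[(trimethylsilyl)oxy]propanoate
Conditions: TMSCl, imidazole, CH2Cl2, 0 °C; non-aqueous work-up
Reagents that add atoms: chlorotrimethylsilane, C[Si](C)(C)Cl
Why: O-silylation turns the alcohol into a latent alkoxide that fluoride can release without any O–H in the medium.

Step 16
Reactants: 29 2-[(2R)-5-methyl-2-(prop-1-en-2-yl)hex-5-en-1-yl]-3,5-bis(methoxymethoxy)-6-(trimethylsilyl)phenyl trifluoromethanesulfonate; 35 methyl (3S)-3-[4-(methoxymethoxy)phenyl]-3-[(trimethylsilyl)oxy]propanoate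
Product: 39 (2S)-5,7-bis(methoxymethoxy)-2-[4-(methoxymethoxy)phenyl]-8-[(2R)-5-methyl-2-(prop-1-en-2-yl)hex-5-en-1-yl]chroman-4-one, via ring A aryne 36 (not isolated), via caesium alkoxide 37 (not isolated), via aryl caesium adduct 38 (not isolated)
Conditions: CsF (3 equiv, dried), 18-crown-6 (0.3 equiv), 35 (1.5 equiv), PhMe, rt → 45 °C, sealed
Reagents that add atoms: none
Why: Proposed new method: fluoride removes the O-silyl group of 35 to give alkoxide 37 and the C-silyl group of 29 with loss of triflate to give the C4a–C8a aryne 36; the alkoxide oxygen adds at C8a, the C4a aryl anion 38 attacks the ester carbonyl and methoxide leaves, so that O1–C8a and C4–C4a form in one operation. The closest known reaction types are the σ-insertion of arynes into the C–O bond of carboxylic acids, which gives ortho-hydroxyaryl ketones, and the aryne annulation of salicylate esters to xanthones; an aliphatic β-oxy ester as partner has not been shown. Ring C closes by a 6-exo-trig addition–elimination of the aryl anion on the ester. No stereocentre is created: C2 keeps the S configuration set in step 14 because none of its four bonds is touched, and C2'' is remote. The selectivity required is the sense of addition across the unsymmetrical triple bond: the inductively withdrawing methoxymethoxy group on C5 bends and polarises the aryne so that oxygen enters at C8a and the charge develops at C4a, ortho to that oxygen, which should outweigh the small hindrance from the C8 benzylic CH2. Acylation must also outrun protonation of the aryl anion, which is why the silyl ether is used: no O–H is present, and the expelled methoxide is silylated by a further molecule of 35, which releases the next alkoxide and leaves no base to open the flavanone to its chalcone.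

Step 17
Reactants: 39 (2S)-5,7-bis(methoxymethoxy)-2-[4-(methoxymethoxy)phenyl]-8-[(2R)-5-methyl-2-(prop-1-en-2-yl)hex-5-en-1-yl]chroman-4-one
Product: 40 remangiflavanone A
Conditions: HCl (1.25 M in MeOH), MeOH/THF, 0 °C → rt
Reagents that add atoms: none
Why: Acid-catalysed methanolysis of the three aryl methoxymethyl acetals (transacetalisation) should proceed under conditions too mild to protonate the two 1,1-disubstituted alkenes or to epimerise C2.

**Compound list**

1 | phloroglucinol | Oc1cc(O)cc(O)c1 | starting material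
2 | chloromethyl methyl ether | COCCl | starting material
3 | 3,5-bis(methoxymethoxy)phenol | COCOc1cc(O)cc(OCOC)c1 | intermediate
4 | N,N-diethylcarbamoyl chloride | CCN(CC)C(Cl)=O | starting material
5 | 3,5-bis(methoxymethoxy)phenyl N,N-diethylcarbamate | CCN(CC)C(=O)Oc1cc(OCOC)cc(OCOC)c1 | intermediate
6 | chlorotrimethylsilane | C[Si](C)(C)Cl | starting material
7 | [2-(diethylcarbamoyloxy)-4,6-bis(methoxymethoxy)phenyl]lithium | CCN(CC)C(=O)Oc1cc(OCOC)cc(OCOC)c1[Li] | intermediate
8 | 3,5-bis(methoxymethoxy)-2-(trimethylsilyl)phenyl N,N-diethylcarbamate | CCN(CC)C(=O)Oc1cc(OCOC)cc(OCOC)c1[Si](C)(C)C | intermediate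
9 | iodine | II | starting material
10 | [2-(diethylcarbamoyloxy)-4,6-bis(methoxymethoxy)-3-(trimethylsilyl)phenyl]lithium | CCN(CC)C(=O)Oc1c([Li])c(OCOC)cc(OCOC)c1[Si](C)(C)C | intermediate
11 | 2-iodo-3,5-bis(methoxymethoxy)-6-(trimethylsilyl)phenyl N,N-diethylcarbamate | CCN(CC)C(=O)Oc1c(I)c(OCOC)cc(OCOC)c1[Si](C)(C)C | intermediate
12 | (R)-(+)-limonene | CC1=CC[C@@H](CC1)C(C)=C | starting material
13 | ozone | [O-][O+]=O | starting material
14 | limonene 1,2-ozonide, 1-methyl-4-(prop-1-en-2-yl)-7,8,9-trioxabicyclo[4.2.1]nonane (isopropenyl centre as in 12, mixture at the acetal carbons) | CC12CC[C@@H](C(C)=C)CC(OO1)O2 | intermediate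
15 | (3R)-6-oxo-3-(prop-1-en-2-yl)heptanal | CC(=O)CC[C@H](CC=O)C(=C)C | intermediate
16 | sodium chlorite | [Na+].[O-]Cl=O | starting material
17 | (3R)-6-oxo-3-(prop-1-en-2-yl)heptanoic acid | CC(=O)CC[C@H](CC(=O)O)C(=C)C | intermediate
18 | methyltriphenylphosphonium bromide | C[P+](c1ccccc1)(c1ccccc1)c1ccccc1.[Br-] | starting material
19 | (3R)-6-methyl-3-(prop-1-en-2-yl)hept-6-enoic acid | C=C(C)CC[C@H](CC(=O)O)C(=C)C | intermediate
20 | 1-hydroxypyridine-2(1H)-thione | ON1C=CC=CC1=S | starting material
21 | iodoform | IC(I)I | starting material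
22 | 2-thioxopyridin-1(2H)-yl (3R)-6-methyl-3-(prop-1-en-2-yl)hept-6-enoate | C=C(C)CC[C@H](CC(=O)ON1C=CC=CC1=S)C(=C)C | intermediate
23 | (3S)-3-(iodomethyl)-2,6-dimethylhepta-1,6-diene | C=C(C)CC[C@H](CI)C(=C)C | intermediate
24 | [(2S)-5-methyl-2-(prop-1-en-2-yl)hex-5-en-1-yl]lithium | C=C(C)CC[C@H](C[Li])C(=C)C | intermediate
25 | chloro[(2S)-5-methyl-2-(prop-1-en-2-yl)hex-5-en-1-yl]zinc | C=C(C)CC[C@H](C[Zn]Cl)C(=C)C | intermediate
26 | 2-[(2R)-5-methyl-2-(prop-1-en-2-yl)hex-5-en-1-yl]-3,5-bis(methoxymethoxy)-6-(trimethylsilyl)phenyl N,N-diethylcarbamate | C=C(C)CC[C@H](Cc1c(OCOC)cc(OCOC)c([Si](C)(C)C)c1OC(=O)N(CC)CC)C(=C)C | intermediate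
27 | 2-[(2R)-5-methyl-2-(prop-1-en-2-yl)hex-5-en-1-yl]-3,5-bis(methoxymethoxy)-6-(trimethylsilyl)phenol | C=C(C)CC[C@H](Cc1c(OCOC)cc(OCOC)c([Si](C)(C)C)c1O)C(=C)C | intermediate
28 | trifluoromethanesulfonic anhydride | O=S(=O)(OS(=O)(=O)C(F)(F)F)C(F)(F)F | starting material
29 | 2-[(2R)-5-methyl-2-(prop-1-en-2-yl)hex-5-en-1-yl]-3,5-bis(methoxymethoxy)-6-(trimethylsilyl)phenyl trifluoromethanesulfonate | C=C(C)CC[C@H](Cc1c(OCOC)cc(OCOC)c([Si](C)(C)C)c1OS(=O)(=O)C(F)(F)F)C(=C)C | intermediate
30 | 4'-hydroxyacetophenone | CC(=O)c1ccc(O)cc1 | starting material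
31 | 4'-(methoxymethoxy)acetophenone | CC(=O)c1ccc(OCOC)cc1 | intermediate
32 | dimethyl carbonate | COC(=O)OC | starting material
33 | methyl 3-[4-(methoxymethoxy)phenyl]-3-oxopropanoate | COCOc1ccc(cc1)C(=O)CC(=O)OC | intermediate
34 | methyl (3S)-3-hydroxy-3-[4-(methoxymethoxy)phenyl]propanoate | O[C@H](c1ccc(OCOC)cc1)CC(=O)OC | intermediate
35 | methyl (3S)-3-[4-(methoxymethoxy)phenyl]-3-[(trimethylsilyl)oxy]propanoate | C[Si](C)(C)O[C@H](c1ccc(OCOC)cc1)CC(=O)OC | intermediate
36 | 3,5-bis(methoxymethoxy)-6-[(2R)-5-methyl-2-(prop-1-en-2-yl)hex-5-en-1-yl]-1,2-didehydrobenzene (ring A aryne) | C=C(C)CC[C@H](CC1=C(OCOC)C=C(OCOC)C#C1)C(=C)C | intermediate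
37 | caesium (1S)-3-methoxy-1-[4-(methoxymethoxy)phenyl]-3-oxopropan-1-olate | [Cs+].[O-][C@H](c1ccc(OCOC)cc1)CC(=O)OC | intermediate
38 | methyl (3S)-3-{2-caesio-3,5-bis(methoxymethoxy)-6-[(2R)-5-methyl-2-(prop-1-en-2-yl)hex-5-en-1-yl]phenoxy}-3-[4-(methoxymethoxy)phenyl]propanoate | C=C(C)CC[C@H](Cc1c(OCOC)cc(OCOC)c([Cs])c1O[C@H](c1ccc(OCOC)cc1)CC(=O)OC)C(=C)C | intermediate
39 | (2S)-5,7-bis(methoxymethoxy)-2-[4-(methoxymethoxy)phenyl]-8-[(2R)-5-methyl-2-(prop-1-en-2-yl)hex-5-en-1-yl]chroman-4-one | C=C(C)CC[C@H](Cc1c(OCOC)cc(OCOC)c2c1O[C@H](c1ccc(OCOC)cc1)CC2=O)C(=C)C | intermediate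
40 | remangiflavanone A, (2S)-5,7-dihydroxy-2-(4-hydroxyphenyl)-8-[(2R)-5-methyl-2-(prop-1-en-2-yl)hex-5-en-1-yl]chroman-4-one | C=C(C)CC[C@H](Cc1c(O)cc(O)c2c1O[C@H](c1ccc(O)cc1)CC2=O)C(=C)C | target

**Totals**

Total step count: 17.
Longest linear sequence: 9 steps (1, 2, 3, 4, 9, 10, 11, 16, 17 from phloroglucinol; equally 5, 6, 7, 8, 9, 10, 11, 16, 17 from limonene).

**Steps most likely to fail**

Step 16 (proposed new method). The aryl anion may be lost by proton transfer from the ester α-CH2 before it acylates. The alkoxide may fragment by retro-aldol cleavage or β-elimination before it meets the aryne. Addition may take the wrong sense across the triple bond, or the aryne may be captured by the pendant isopropenyl group in an ene reaction. The fallback uses aryne chemistry that is already established and sets out from triflate 29. With acetic acid and CsF in THF (sealed tube, 125 °C), the carboxylate should add at C8a and the acetyl group shift to C4a (carboxylic acid C–O insertion), giving 1-{2-hydroxy-4,6-bis(methoxymethoxy)-3-[(2R)-5-methyl-2-(prop-1-en-2-yl)hex-5-en-1-yl]phenyl}ethan-1-one F1. Claisen–Schmidt condensation with commercial 4-(methoxymethoxy)benzaldehyde (KOH, EtOH, rt) should give (E)-1-{2-hydroxy-4,6-bis(methoxymethoxy)-3-[(2R)-5-methyl-2-(prop-1-en-2-yl)hex-5-en-1-yl]phenyl}-3-[4-(methoxymethoxy)phenyl]prop-2-en-1-one F2. Oxa-Michael closure (NaOAc, EtOH, reflux) should give the flavanone as both C2 epimers, 39 and (2R)-5,7-bis(methoxymethoxy)-2-[4-(methoxymethoxy)phenyl]-8-[(2R)-5-methyl-2-(prop-1-en-2-yl)hex-5-en-1-yl]chroman-4-one F3. These are separated by preparative HPLC on a chiral stationary phase, and F3 is returned to the equilibration. Stereocontrol at C2 is given up in exchange for known bond-forming steps. The fallback rejoins the route at 39.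

Step 8. The primary radical may cyclise onto the 5,6-alkene or undergo a vinyl shift before iodine transfer, and iodine-centred radicals may add to the alkenes. The fallback is an ionic one-carbon degradation and sets out from acid 19. Double deprotonation (LDA, 2.2 equiv, THF, −78 → 0 °C) and oxygenation of the dianion (O2, then P(OEt)3) should give (3S)-2-hydroxy-6-methyl-3-(prop-1-en-2-yl)hept-6-enoic acid F4 as a mixture at C2. Oxidative decarboxylation with Pb(OAc)4 (PhH, 0 °C) should give (2S)-5-methyl-2-(prop-1-en-2-yl)hex-5-enal F5. Because this aldehyde can epimerise, it is reduced at once (NaBH4, MeOH, −20 °C) to (2S)-5-methyl-2-(prop-1-en-2-yl)hex-5-en-1-ol F6. I2, PPh3 and imidazole (CH2Cl2, 0 °C) then convert F6 into iodide 23, where the route is rejoined.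

Step 9. Oxidative addition and transmetalation at the di-ortho-substituted aryl iodide may be slow, so that β-hydride elimination or protodemetalation of the alkylzinc takes over. The fallback reverses the roles of the partners and uses no palladium. It sets out from silyl carbamate 8, which is lithiated as in step 4 to aryllithium 10 and transmetalated with MgBr2·OEt2 (THF, −78 → 0 °C) to bromo[2-(diethylcarbamoyloxy)-4,6-bis(methoxymethoxy)-3-(trimethylsilyl)phenyl]magnesium F7. Copper-catalysed alkylation of this Grignard reagent with iodide 23 (Li2CuCl4 cat., THF, 0 °C → rt) should give 26, where the route is rejoined.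

**Further compounds**

F1 | step 16 | 1-{2-hydroxy-4,6-bis(methoxymethoxy)-3-[(2R)-5-methyl-2-(prop-1-en-2-yl)hex-5-en-1-yl]phenyl}ethan-1-one | C=C(C)CC[C@H](Cc1c(OCOC)cc(OCOC)c(C(C)=O)c1O)C(=C)C
F2 | step 16 | (E)-1-{2-hydroxy-4,6-bis(methoxymethoxy)-3-[(2R)-5-methyl-2-(prop-1-en-2-yl)hex-5-en-1-yl]phenyl}-3-[4-(methoxymethoxy)phenyl]prop-2-en-1-one | C=C(C)CC[C@H](Cc1c(OCOC)cc(OCOC)c(C(=O)/C=C/c2ccc(OCOC)cc2)c1O)C(=C)C
F3 | step 16 | (2R)-5,7-bis(methoxymethoxy)-2-[4-(methoxymethoxy)phenyl]-8-[(2R)-5-methyl-2-(prop-1-en-2-yl)hex-5-en-1-yl]chroman-4-one | C=C(C)CC[C@H](Cc1c(OCOC)cc(OCOC)c2c1O[C@@H](c1ccc(OCOC)cc1)CC2=O)C(=C)C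
F4 | step 8 | (3S)-2-hydroxy-6-methyl-3-(prop-1-en-2-yl)hept-6-enoic acid (mixture at C2) | C=C(C)CC[C@H](C(O)C(=O)O)C(=C)C
F5 | step 8 | (2S)-5-methyl-2-(prop-1-en-2-yl)hex-5-enal | C=C(C)CC[C@H](C=O)C(=C)C
F6 | step 8 | (2S)-5-methyl-2-(prop-1-en-2-yl)hex-5-en-1-ol | C=C(C)CC[C@H](CO)C(=C)C
F7 | step 9 | bromo[2-(diethylcarbamoyloxy)-4,6-bis(methoxymethoxy)-3-(trimethylsilyl)phenyl]magnesium | Br[Mg]c1c(OCOC)cc(OCOC)c([Si](C)(C)C)c1OC(=O)N(CC)CC
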